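Ring B of the tetralin is cut at C2–C3 and C4–C4a. Both bonds are made in one photoredox radical [4+2] annulation: the primary C2 radical from an open-chain 2-aryl-1-iodoalkane (C1, C11 and C15 already set) adds to phenyl vinyl sulfone, and the α-sulfonyl radical closes onto C4a. The step exploits ring A: the oxygen on C5 activates the ortho carbon C4a, and the carboxyl on C8 blocks the para position. The sulfone is temporary: the C5 phenoxide later expels it as an ortho-quinone methide (O–C5–C4a–C4), to which the C4 methyl is added trans to the C1 side chain.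

Key step: step 9

Numbering: tetralin numbering of the target is used throughout. C1 carries the side chain, C4 the methyl group, C5 the hydroxyl and C8 the carboxyl; the side chain runs from C11 (CH–CH3) to C16 (CH2–O).

Assumption: Ru(OAc)2[(R)-BINAP] hydrogenates the (E)-2-methylallylic alcohol of step 3 with the facial sense known for geraniol, which corresponds to the (7R) center.

Step 1
Reactants: 1 (S)-citronellic acid; 2 4-benzyloxazolidin-2-one (the enantiomer that gives (2S)-10 in step 6)
Product: 3 4-benzyl-3-[(3S)-3,7-dimethyloct-6-enoyl]oxazolidin-2-one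
Conditions: t-BuCOCl, Et3N, THF, −20 °C; then 2, LiCl, rt
Reagents that add atoms: none
Why: N-acylation of the Evans auxiliary through the pivaloyl mixed anhydride joins the two starting materials without touching the C3 center of the acid, which becomes C11 of the target.

Step 2
Reactants: 3 4-benzyl-3-[(3S)-3,7-dimethyloct-6-enoyl]oxazolidin-2-one
Product: 4 4-benzyl-3-[(3S,6E)-8-hydroxy-3,7-dimethyloct-6-enoyl]oxazolidin-2-one
Conditions: SeO2 (0.5 equiv), t-BuOOH, CH2Cl2, rt
Reagents that add atoms: tert-butyl hydroperoxide, CC(C)(C)OO (source of the new oxygen, passed on by SeO2)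
Why: Sharpless allylic oxidation (ene reaction, then [2,3]-sigmatropic shift) attacks the (E)-methyl group at the more substituted end of the trisubstituted alkene and should give the (E)-allylic alcohol.

Step 3
Reactants: 4 4-benzyl-3-[(3S,6E)-8-hydroxy-3,7-dimethyloct-6-enoyl]oxazolidin-2-one
Product: 5 4-benzyl-3-[(3S,7R)-8-hydroxy-3,7-dimethyloctanoyl]oxazolidin-2-one
Conditions: H2 (50 atm), Ru(OAc)2[(R)-BINAP] (1 mol%), MeOH, rt
Reagents that add atoms: none
Why: Noyori hydroxyl-directed asymmetric hydrogenation of the allylic alcohol sets the (7R) methyl center (C15 of the target) under catalyst control, independent of the remote C3 center, and leaves the imide and the phenyl ring alone.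

Step 4
Reactants: 5 4-benzyl-3-[(3S,7R)-8-hydroxy-3,7-dimethyloctanoyl]oxazolidin-2-one
Product: 6 4-benzyl-3-[(3S,7R)-8-(benzyloxy)-3,7-dimethyloctanoyl]oxazolidin-2-one
Conditions: BnOC(=NH)CCl3, TfOH (5 mol%), CH2Cl2/cyclohexane, rt
Reagents that add atoms: benzyl 2,2,2-trichloroacetimidate, N=C(OCc1ccccc1)C(Cl)(Cl)Cl
Why: Acid-catalysed O-benzylation with the trichloroacetimidate protects the primary alcohol without base, so the imide is neither enolised nor cleaved.

Step 5
Reactants: 7 2-bromo-4-methoxybenzoic acid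
Product: 8 tert-butyl 2-bromo-4-methoxybenzoate
Conditions: Boc2O, DMAP (cat.), t-BuOH, 40 °C
Reagents that add atoms: di-tert-butyl dicarbonate, CC(C)(C)OC(=O)OC(=O)OC(C)(C)C
Why: DMAP-catalysed esterification through the mixed carbonic anhydride gives the tert-butyl ester, chosen because it resists hydride, alkoxide and Grignard reagents and is a poor partner for lactonisation with the C2 oxygen later.

Step 6
Reactants: 6 4-benzyl-3-[(3S,7R)-8-(benzyloxy)-3,7-dimethyloctanoyl]oxazolidin-2-one; 8 tert-butyl 2-bromo-4-methoxybenzoate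
Product: 10 tert-butyl 2-[(2S,3S,7R)-1-(4-benzyl-2-oxooxazolidin-3-yl)-8-(benzyloxy)-3,7-dimethyl-1-oxooctan-2-yl]-4-methoxybenzoate, via silyl ketene aminal 9 (not isolated)
Conditions: NaN(SiMe3)2, Me3SiCl, THF, −78 °C; then 8, Pd(dba)2 (5 mol%), P(t-Bu)3 (10 mol%), ZnF2 (0.5 equiv), DMF, 80 °C
Reagents that add atoms: chlorotrimethylsilane, C[Si](C)(C)Cl (its atoms stay only in intermediate 9)
Why: Hartwig palladium-catalysed α-arylation of the trimethylsilyl enolate of an Evans imide, run with ZnF2 and no strong base so that the acidic α-aryl center should not epimerise; the aryl group is delivered to the face of the (Z)-enolate opposite the benzyl group of the auxiliary, which sets C1 next to the fixed C11 center.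

Step 7
Reactants: 10 tert-butyl 2-[(2S,3S,7R)-1-(4-benzyl-2-oxooxazolidin-3-yl)-8-(benzyloxy)-3,7-dimethyl-1-oxooctan-2-yl]-4-methoxybenzoate
Product: 11 tert-butyl 2-[(2S,3S,7R)-8-(benzyloxy)-1-hydroxy-3,7-dimethyloctan-2-yl]-4-methoxybenzoate
Conditions: LiBH4, MeOH (1 equiv), Et2O, 0 °C
Reagents that add atoms: none
Why: Reductive removal of the Evans auxiliary (hydride attack at the exocyclic imide carbonyl) gives the primary alcohol at C2 with C1 intact, while the hindered tert-butyl ester and the benzyl ether are not reduced.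

Step 8
Reactants: 11 tert-butyl 2-[(2S,3S,7R)-8-(benzyloxy)-1-hydroxy-3,7-dimethyloctan-2-yl]-4-methoxybenzoate
Product: 12 tert-butyl 2-[(2S,3S,7R)-8-(benzyloxy)-1-iodo-3,7-dimethyloctan-2-yl]-4-methoxybenzoate
Conditions: I2, PPh3, imidazole, CH2Cl2, 0 °C
Reagents that add atoms: iodine, II
Why: Appel-type iodination by SN2 at the primary carbon C2, kept cold so that iodide outruns participation of the neighbouring ester carbonyl; no stereocenter is touched.

Step 9
Reactants: 12 tert-butyl 2-[(2S,3S,7R)-8-(benzyloxy)-1-iodo-3,7-dimethyloctan-2-yl]-4-methoxybenzoate; 13 phenyl vinyl sulfone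
Product: 14 tert-butyl (8S)-8-[(2S,6R)-7-(benzyloxy)-6-methylheptan-2-yl]-4-methoxy-5-(phenylsulfonyl)-5,6,7,8-tetrahydronaphthalene-1-carboxylate (both C5 epimers)
Conditions: 13 (3 equiv), fac-Ir(ppy)3 (2 mol%), 2,6-lutidine, DMSO, blue LEDs, rt
Reagents that add atoms: none
Why: Photoexcited fac-Ir(ppy)3 transfers an electron to the C–I bond, the primary C2 radical adds to the CH2 terminus of 13 (bond C2–C3), the electrophilic α-sulfonyl radical at C4 attacks C4a of ring A (bond C4–C4a), and the cyclohexadienyl radical is oxidised by the tetravalent iridium complex and deprotonated by lutidine, which restores the arene. The closest known reaction type is the radical [4+2] annulation of 2-arylethyl-type radicals with alkenes (Citterio-type addition followed by homolytic aromatic substitution), here in a redox-neutral photoredox form with a Giese acceptor. Ring B is closed in the six-membered Ar2-6 mode by attack on the ortho carbon of the arene. The only new center, C4, is formed without control as both epimers, which is harmless because it becomes planar again in step 11, and C1, C11 and C15 never carry spin. The step needs ring closure at C4a and not at C8: the C5 oxygen activates its ortho carbon C4a towards the electrophilic radical, whereas C8, para to that oxygen, is blocked and deactivated by the ester. The saturated, benzyl-protected side chain offers no alkene or weak C–H bond for cyclisation or 1,5-hydrogen transfer of the C2 radical, and the excess of 13 lets addition outrun its reduction.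

Step 10
Reactants: 14 tert-butyl (8S)-8-[(2S,6R)-7-(benzyloxy)-6-methylheptan-2-yl]-4-methoxy-5-(phenylsulfonyl)-5,6,7,8-tetrahydronaphthalene-1-carboxylate
Product: 15 (8S)-4-hydroxy-8-[(2S,6R)-7-hydroxy-6-methylheptan-2-yl]-5-(phenylsulfonyl)-5,6,7,8-tetrahydronaphthalene-1-carboxylic acid (both C5 epimers)
Conditions: BBr3 (6 equiv), CH2Cl2, −78 to 0 °C; then H2O, 0 °C
Reagents that add atoms: none
Why: BBr3 cleaves the aryl methyl ether, the benzyl ether and the tert-butyl ester in one Lewis-acid operation through bromoborane intermediates, and the cold, base-free work-up keeps the ortho-hydroxybenzyl sulfone from eliminating.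

Step 11
Reactants: 15 (8S)-4-hydroxy-8-[(2S,6R)-7-hydroxy-6-methylheptan-2-yl]-5-(phenylsulfonyl)-5,6,7,8-tetrahydronaphthalene-1-carboxylic acid
Product: 17 (5R,8S)-4-hydroxy-8-[(2S,6R)-7-hydroxy-6-methylheptan-2-yl]-5-methyl-5,6,7,8-tetrahydronaphthalene-1-carboxylic acid, via ortho-quinone methide 16 (not isolated)
Conditions: MeMgBr (6 equiv), THF, −40 °C to rt; then aq. NH4Cl, HCl to pH 3
Reagents that add atoms: methylmagnesium bromide, C[Mg]Br
Why: The magnesium phenoxide expels benzenesulfinate by 1,4-elimination to give the ortho-quinone methide, and 1,4-addition of the Grignard reagent to C4 restores ring A (ortho-hydroxybenzyl sulfone chemistry); the methyl group enters along the axial trajectory on the face opposite the C1 side chain, which peri strain with the C8 carboxylate holds pseudo-axial, so the 1,4-trans (5R) center should result.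

Step 12
Reactants: 17 (5R,8S)-4-hydroxy-8-[(2S,6R)-7-hydroxy-6-methylheptan-2-yl]-5-methyl-5,6,7,8-tetrahydronaphthalene-1-carboxylic acid; 18 4-methylpent-3-enoic acid
Product: 19 (5R,8S)-4-hydroxy-5-methyl-8-[(2S,6R)-6-methyl-7-[(4-methylpent-3-enoyl)oxy]heptan-2-yl]-5,6,7,8-tetrahydronaphthalene-1-carboxylic acid
Conditions: Novozym 435 (immobilised Candida antarctica lipase B), 4 Å molecular sieves, 2-methylbutan-2-ol, 45 °C
Reagents that add atoms: none
Why: Lipase-catalysed esterification acylates only the primary aliphatic alcohol, since the enzyme accepts neither the phenol as nucleophile nor the hindered benzoic acid as acyl donor, and the neutral conditions should not move the β,γ-double bond of the acyl group into conjugation.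

Compound list
1 | (S)-citronellic acid, (3S)-3,7-dimethyloct-6-enoic acid | C[C@@H](CCC=C(C)C)CC(=O)O | starting material
2 | 4-benzyloxazolidin-2-one (one enantiomer; the SMILES of 2–6, 9 and 10 omit the configuration of the auxiliary) | O=C1NC(Cc2ccccc2)CO1 | starting material
3 | 4-benzyl-3-[(3S)-3,7-dimethyloct-6-enoyl]oxazolidin-2-one | C[C@@H](CCC=C(C)C)CC(=O)N1C(Cc2ccccc2)COC1=O | intermediate
4 | 4-benzyl-3-[(3S,6E)-8-hydroxy-3,7-dimethyloct-6-enoyl]oxazolidin-2-one | C[C@@H](CC/C=C(\C)CO)CC(=O)N1C(Cc2ccccc2)COC1=O | intermediate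
5 | 4-benzyl-3-[(3S,7R)-8-hydroxy-3,7-dimethyloctanoyl]oxazolidin-2-one | C[C@@H](CCC[C@@H](C)CO)CC(=O)N1C(Cc2ccccc2)COC1=O | intermediate
6 | 4-benzyl-3-[(3S,7R)-8-(benzyloxy)-3,7-dimethyloctanoyl]oxazolidin-2-one | C[C@@H](CCC[C@@H](C)COCc1ccccc1)CC(=O)N1C(Cc2ccccc2)COC1=O | intermediate
7 | 2-bromo-4-methoxybenzoic acid | COc1ccc(C(=O)O)c(Br)c1 | starting material
8 | tert-butyl 2-bromo-4-methoxybenzoate | COc1ccc(C(=O)OC(C)(C)C)c(Br)c1 | intermediate
9 | (Z)-O-trimethylsilyl ketene N,O-acetal of 6 (silyl ketene aminal) | C[C@@H](CCC[C@@H](C)COCc1ccccc1)/C=C(\O[Si](C)(C)C)N1C(Cc2ccccc2)COC1=O | intermediate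
10 | tert-butyl 2-[(2S,3S,7R)-1-(4-benzyl-2-oxooxazolidin-3-yl)-8-(benzyloxy)-3,7-dimethyl-1-oxooctan-2-yl]-4-methoxybenzoate | C[C@@H](CCC[C@@H](C)COCc1ccccc1)[C@@H](c1cc(OC)ccc1C(=O)OC(C)(C)C)C(=O)N1C(Cc2ccccc2)COC1=O | intermediate
11 | tert-butyl 2-[(2S,3S,7R)-8-(benzyloxy)-1-hydroxy-3,7-dimethyloctan-2-yl]-4-methoxybenzoate | C[C@@H](CCC[C@@H](C)COCc1ccccc1)[C@@H](c1cc(OC)ccc1C(=O)OC(C)(C)C)CO | intermediate
12 | tert-butyl 2-[(2S,3S,7R)-8-(benzyloxy)-1-iodo-3,7-dimethyloctan-2-yl]-4-methoxybenzoate | C[C@@H](CCC[C@@H](C)COCc1ccccc1)[C@@H](c1cc(OC)ccc1C(=O)OC(C)(C)C)CI | intermediate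
13 | phenyl vinyl sulfone | C=CS(=O)(=O)c1ccccc1 | starting material
14 | tert-butyl (8S)-8-[(2S,6R)-7-(benzyloxy)-6-methylheptan-2-yl]-4-methoxy-5-(phenylsulfonyl)-5,6,7,8-tetrahydronaphthalene-1-carboxylate (C5 epimers) | C[C@@H](CCC[C@@H](C)COCc1ccccc1)[C@@H]1CCC(S(=O)(=O)c2ccccc2)c2c(OC)ccc(C(=O)OC(C)(C)C)c21 | intermediate
15 | (8S)-4-hydroxy-8-[(2S,6R)-7-hydroxy-6-methylheptan-2-yl]-5-(phenylsulfonyl)-5,6,7,8-tetrahydronaphthalene-1-carboxylic acid (C5 epimers) | C[C@@H](CCC[C@@H](C)CO)[C@@H]1CCC(S(=O)(=O)c2ccccc2)c2c(O)ccc(C(=O)O)c21 | intermediate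
16 | ortho-quinone methide, (8S)-8-[(2S,6R)-7-hydroxy-6-methylheptan-2-yl]-4-oxo-4,6,7,8-tetrahydronaphthalene-1-carboxylic acid (present as its magnesium salt) | C[C@@H](CCC[C@@H](C)CO)[C@@H]1CCC=C2C(=O)C=CC(C(=O)O)=C21 | intermediate
17 | (5R,8S)-4-hydroxy-8-[(2S,6R)-7-hydroxy-6-methylheptan-2-yl]-5-methyl-5,6,7,8-tetrahydronaphthalene-1-carboxylic acid | C[C@@H](CCC[C@@H](C)CO)[C@@H]1CC[C@@H](C)c2c(O)ccc(C(=O)O)c21 | intermediate
18 | 4-methylpent-3-enoic acid | CC(C)=CCC(=O)O | starting material
19 | (5R,8S)-4-hydroxy-5-methyl-8-[(2S,6R)-6-methyl-7-[(4-methylpent-3-enoyl)oxy]heptan-2-yl]-5,6,7,8-tetrahydronaphthalene-1-carboxylic acid (CNP0545998.1) | CC(C)=CCC(=O)OC[C@H](C)CCC[C@H](C)[C@@H]1CC[C@@H](C)c2c(O)ccc(C(=O)O)c21 | target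

Total step count: 12

Longest linear sequence: 11 steps (steps 1, 2, 3, 4, 6, 7, 8, 9, 10, 11, 12; step 5 is the one-step side branch to the aryl bromide).

Steps most likely to fail

Step 9 (key step). Electron transfer to the unactivated primary iodide may be slow, so that the C2 radical is reduced, or the α-sulfonyl radical oligomerises with the sulfone before it closes onto C4a. The fallback makes the two bonds one after the other and sets out from iodide 12. Tin-free reductive Giese addition of 12 to 13 ((Me3Si)3SiH, AIBN, toluene, 80 °C) should give the open-chain sulfone tert-butyl 2-[(4S,5S,9R)-10-(benzyloxy)-5,9-dimethyl-1-(phenylsulfonyl)decan-4-yl]-4-methoxybenzoate F1. Deprotonation next to sulfur and bromination (LiN(i-Pr)2, THF, −78 °C; then CBr4) should give the α-bromo sulfone tert-butyl 2-[(4S,5S,9R)-10-(benzyloxy)-1-bromo-5,9-dimethyl-1-(phenylsulfonyl)decan-4-yl]-4-methoxybenzoate F2. F2 is an activated halide that Ru(bpy)3Cl2 reduces readily under visible light; its α-sulfonyl radical closes onto C4a (Ru(bpy)3Cl2, 2,6-lutidine, DMF, blue LEDs), and the sequence comes back to the route at 14.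

Step 11. The ortho-quinone methide may be lost by tautomerisation to the C3=C4 styrene, the Grignard reagent may deprotonate C4 of the sulfone instead of triggering the elimination, or facial discrimination at C4 may be incomplete on the magnesium tri-salt. The fallback sets out from the fully protected sulfone 14 and avoids the quinone methide. Lewis-acid ionisation of the benzylic sulfone, whose cation is stabilised by the ortho methoxy group, with methyl transfer from aluminium (AlMe3, CH2Cl2, −78 to 0 °C) should give tert-butyl (5R,8S)-8-[(2S,6R)-7-(benzyloxy)-6-methylheptan-2-yl]-4-methoxy-5-methyl-5,6,7,8-tetrahydronaphthalene-1-carboxylate F3, with the methyl again entering anti to the pseudo-axial C1 side chain. Global deprotection of F3 with BBr3 under the conditions of step 10 comes back to the route at 17.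

Step 6. Coupling of the hindered ortho-ester bromide may be sluggish, and the α-aryl imide may epimerise at C1 under the conditions, which would erode the diastereocontrol of the auxiliary. The fallback sets out from imide 6 and sets C1 by dynamic kinetic resolution instead. Methanolysis (NaOMe, MeOH, 0 °C) should give methyl (3S,7R)-8-(benzyloxy)-3,7-dimethyloctanoate F4. Palladium-catalysed α-arylation of its lithium enolate with 8 (LiN(SiMe3)2, Pd(dba)2, P(t-Bu)3, toluene, rt) should give tert-butyl 2-[(3S,7R)-8-(benzyloxy)-1-methoxy-3,7-dimethyl-1-oxooctan-2-yl]-4-methoxybenzoate F5 as a mixture of C2 epimers. Selective reduction of the methyl ester (i-Bu2AlH, toluene, −78 °C) should give the configurationally labile α-aryl aldehyde tert-butyl 2-[(3S,7R)-8-(benzyloxy)-3,7-dimethyl-1-oxooctan-2-yl]-4-methoxybenzoate F6. Ruthenium-catalysed hydrogenation of F6 under base-mediated epimerisation (H2, RuCl2(xylBINAP)(DAIPEN) in the enantiomeric form that gives the 2S alcohol, KOt-Bu, i-PrOH) comes back to the route at alcohol 11.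

Further compounds
F1 | step 9 | tert-butyl 2-[(4S,5S,9R)-10-(benzyloxy)-5,9-dimethyl-1-(phenylsulfonyl)decan-4-yl]-4-methoxybenzoate | C[C@@H](CCC[C@@H](C)COCc1ccccc1)[C@@H](c1cc(OC)ccc1C(=O)OC(C)(C)C)CCCS(=O)(=O)c1ccccc1
F2 | step 9 | tert-butyl 2-[(4S,5S,9R)-10-(benzyloxy)-1-bromo-5,9-dimethyl-1-(phenylsulfonyl)decan-4-yl]-4-methoxybenzoate (C1 epimers) | C[C@@H](CCC[C@@H](C)COCc1ccccc1)[C@@H](c1cc(OC)ccc1C(=O)OC(C)(C)C)CCC(Br)S(=O)(=O)c1ccccc1
F3 | step 11 | tert-butyl (5R,8S)-8-[(2S,6R)-7-(benzyloxy)-6-methylheptan-2-yl]-4-methoxy-5-methyl-5,6,7,8-tetrahydronaphthalene-1-carboxylate | C[C@@H](CCC[C@@H](C)COCc1ccccc1)[C@@H]1CC[C@@H](C)c2c(OC)ccc(C(=O)OC(C)(C)C)c21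
F4 | step 6 | methyl (3S,7R)-8-(benzyloxy)-3,7-dimethyloctanoate | C[C@@H](CCC[C@@H](C)COCc1ccccc1)CC(=O)OC
F5 | step 6 | tert-butyl 2-[(3S,7R)-8-(benzyloxy)-1-methoxy-3,7-dimethyl-1-oxooctan-2-yl]-4-methoxybenzoate (C2 epimers) | C[C@@H](CCC[C@@H](C)COCc1ccccc1)C(c1cc(OC)ccc1C(=O)OC(C)(C)C)C(=O)OC
F6 | step 6 | tert-butyl 2-[(3S,7R)-8-(benzyloxy)-3,7-dimethyl-1-oxooctan-2-yl]-4-methoxybenzoate (C2 epimers) | C[C@@H](CCC[C@@H](C)COCc1ccccc1)C(c1cc(OC)ccc1C(=O)OC(C)(C)C)C=O
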